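Readings and results were generated by integration from invented constants; noise was put on by code.

**Fading rate.** This flask slows.

| setting | south-west | west | flask |
|---|---|---|---|
| free monomer | 0.12 M | 0.12 M | 0.12 M |
| protic impurity | 2.4 mM | 1.6 mM | 2.40 mM |
| initiator | 0.31 mol% | 0.31 mol% | 0.31 mol% |
| remark | the very flask that is asked about, followed so far | run made earlier |  |
| time |  |  | 5.0 min |

| run | time / s | monomer in chains / % | free monomer / % |
|---|---|---|---|
| south-west | 10.0 | 8.4 | 88.9 |
| south-west | 12.0 | 10.3 | 88.1 |
| south-west | 20.0 | 16.3 | 82.5 |
| south-west | 40.0 | 26.7 | 71.7 |
| south-west | 60.0 | 34.1 | 64.2 |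
| west | 20.0 | 16.4 | 82.8 |
| west | 40.0 | 26.8 | 72.5 |
| west | 60.0 | 33.9 | 64.2 |
| west | 80.0 | 38.7 | 59.1 |
| west | 90.0 | 41.5 | 56.5 |
| west | 120 | 45.8 | 51.9 |

(scatter of a reading: 0.5 percentage points)

- the average divides the monomer in chains by the number of chains, living and dead together; two radicals that join make one chain
- the earlier runs do not show the number of chains; that part of a forecast is a guess

1. average number of monomer units in a chain (living and dead chains, two that joined counted as one) at 5.0 min
2. part of the free monomer that has reacted at 5.0 min

**Log left.** Free monomer is reckoned here by what is left. The log left, ln(charged amount over amount present), stands in the west run at 0.322 after 40.0 s, 0.526 after 80.0 s and 0.656 after 120 s. The second of these gains is 0.636 of the first. Continuing that series to 5.0 min gives 57.4% reacted.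

**Wider steps.** The weak link is the short step, since a scatter of 0.5 percentage points weighs on gains this small. At 60.0 s the west run reads 64.2% free monomer and the south-west run 64.2%. In the west run, over steps of that length, the gain in log left divided by the gain before it, the keep factor, reads 0.480. Then 3.00 further steps add 0.175, so the estimate for 5.0 min is a log left of 0.830 and 56.4% reacted. The readings show no number of chains, so dp remains a guess.

**The forecast.** The forecast gives 61% (54% to 68%) reacted and dp 130 (40 to 340): “Radicals are being lost, a dead-end polymerisation.” The reckoning here stands lower on conversion.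

**The result.** The flask gives 56.3% reacted and dp 174.

    initiator → 2 initiating radical (k = 0.0240 s⁻¹)
    free monomer + initiating radical → growing radical + monomer in chains (k = 2.30 × 10⁵ L mol⁻¹ s⁻¹)
    free monomer + growing radical → monomer in chains + growing radical, rate k3*[growing radical]*[free monomer] (k = 8900 L mol⁻¹ s⁻¹)
    2 growing radical → dead chain (k = 7.40 × 10⁶ L mol⁻¹ s⁻¹)
    free monomer → decomposition product (k = 1.60 × 10⁻⁵ s⁻¹)
    protic impurity + free monomer → quenched substrate (k = 5.90 L mol⁻¹ s⁻¹)

**Falling initiator.** The flask's log left is 0.828, where the keep factor of 0.480 gave 0.830. Read at 80 s, the same series leaves 58.7% free monomer, and that flask holds 58.8%. The fall of initiator is the largest single effect on the average chain in this flask, though not the main reason: the run without that fall gives 42.2 units against 174.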